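**Assumption:** the target is treated as the open 6‑hydroxy 18‑aldehyde as drawn; any ring–chain equilibrium with its 6,18‑lactol is regarded as the same compound.

**Numbering used:** labdane numbering for bicyclic compounds (decalin C1–C10, chain C11–C15, C16 = methyl on C13, C17 = exocyclic CH2 on C8, C18 = 4α carbon, C19 = 4β‑methyl, C20 = 10β‑methyl); acyclic compounds carry systematic names.

## Retrosynthetic overview

1. Target 20 ⇐ hydroxy dialdehyde 16 + silyloxyfuran 18: the last C–C bond is a catalytic asymmetric vinylogous Mukaiyama aldol that sets C15 and the lactone carbon; the butenolide ring is brought in intact.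
2. 16 ⇐ bicyclic triol 11 by C2 (acetylide) and C1 + C1 (methylalumination/formaldehyde) chain extension, then one chemoselective oxidation of both primary alcohols.
3. 11 ⇐ acyclic epoxy diene diol 10 by one head‑to‑tail bicyclization in the biosynthetic order (ring A, then ring B, ending as the 8(17)‑alkene), run as a radical cascade from a C4–C18 oxirane so that C18 emerges oxygenated; the single C6 carbinol relays absolute configuration to C4, C5, C9 and C10.
4. 10 ⇐ 5‑bromopent‑1‑ene by two Zr‑catalysed methylaluminations (both E‑trisubstituted alkenes), an organocatalytic asymmetric propargylation (C6), a Wacker oxidation and a sulfonium ylide.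
5. No protecting groups are used on the main chain.

## Route

**Step 1**
Reactants: 1 5‑bromopent‑1‑ene
Product: 2 hept‑1‑en‑6‑yne
Conditions: LiC≡CH·H2NCH2CH2NH2 (1.3 equiv), DMSO, 10 °C → rt
Reagents that add atoms: lithium acetylide ethylenediamine complex, [Li+].[C-]#C.NCCN
Why: SN2 alkylation of the acetylide by a primary bromide (acetylide alkylation); no stereocentre is involved.

**Step 2**
Reactants: 2 hept‑1‑en‑6‑yne
Product: 4 (2E)‑3‑methylocta‑2,7‑dien‑1‑ol, via alkenyl(dimethyl)alane 3 (not isolated)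
Conditions: Me3Al (2 equiv), Cp2ZrCl2 (0.25 equiv), CH2Cl2, 0 °C → rt; evaporate; n‑BuLi, THF, −78 °C; (CH2O)n, → rt; 1 M HCl
Reagents that add atoms: trimethylaluminium, C[Al](C)C; formaldehyde (as paraformaldehyde), C=O
Why: Negishi zirconium‑catalysed syn‑methylalumination of the terminal alkyne (the terminal alkene is left alone) puts CH3 and Al cis, and the alanate adds to formaldehyde with retention, fixing the E alkene that becomes C5=C10.

**Step 3**
Reactants: 4 (2E)‑3‑methylocta‑2,7‑dien‑1‑ol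
Product: 5 (2E)‑3‑methylocta‑2,7‑dienal
Conditions: MnO2 (15 equiv), CH2Cl2, rt
Reagents that add atoms: none
Why: allylic alcohol oxidation with MnO2, which does not isomerise the E enal.

**Step 4**
Reactants: 5 (2E)‑3‑methylocta‑2,7‑dienal
Product: 6 (4S,5E)‑6‑methylundeca‑5,10‑dien‑1‑yn‑4‑ol
Conditions: allenyl‑B(pin) (1.5 equiv), (S)‑TRIP [(S)‑3,3′‑bis(2,4,6‑triisopropylphenyl)‑1,1′‑binaphthyl‑2,2′‑diyl hydrogen phosphate] (5 mol %), 4 Å MS, toluene, −20 °C; aq. NaHCO3
Reagents that add atoms: 2‑allenyl‑4,4,5,5‑tetramethyl‑1,3,2‑dioxaborolane, C=C=CB1OC(C)(C)C(C)(C)O1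
Why: chiral‑phosphoric‑acid‑catalysed propargylboration (SE2′ through a six‑membered chair with the acid hydrogen‑bonded to a boronate oxygen); the (S)‑acid directs Si‑face attack and sets the (S)‑carbinol that becomes C6, the only stereocentre before the cyclization.

**Step 5**
Reactants: 6 (4S,5E)‑6‑methylundeca‑5,10‑dien‑1‑yn‑4‑ol
Product: 8 (3E,6S,7E)‑4,8‑dimethyltrideca‑3,7,12‑triene‑1,6‑diol, via alkenyl(dimethyl)alane alkoxide 7 (not isolated)
Conditions: Me3Al (3.2 equiv), Cp2ZrCl2 (0.3 equiv), CH2Cl2, 0 °C → rt (no heating); evaporate; n‑BuLi, THF, −78 °C; oxirane, −78 → 0 °C; aq. Rochelle salt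
Reagents that add atoms: trimethylaluminium, C[Al](C)C; oxirane, C1CO1
Why: a second Negishi syn‑methylalumination (kept at or below rt so the homopropargylic alkoxide does not isomerise the alkenylalane) and alanate opening of oxirane give the E alkene that becomes C8=C9 and add C11–C12; the carbinol is not touched.

**Step 6**
Reactants: 8 (3E,6S,7E)‑4,8‑dimethyltrideca‑3,7,12‑triene‑1,6‑diol
Product: 9 (6E,8S,10E)‑8,13‑dihydroxy‑6,10‑dimethyltrideca‑6,10‑dien‑2‑one
Conditions: PdCl2 (10 mol %), CuCl (1 equiv), O2 (1 atm), DMF/H2O 7:1, rt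
Reagents that add atoms: water, O
Why: Tsuji–Wacker oxidation, Markovnikov and selective for the monosubstituted terminal alkene over the two trisubstituted ones, unmasks the methyl ketone that becomes C4/C19.

**Step 7**
Reactants: 9 (6E,8S,10E)‑8,13‑dihydroxy‑6,10‑dimethyltrideca‑6,10‑dien‑2‑one
Product: 10 (3E,6S,7E)‑4,8‑dimethyl‑11‑(2‑methyloxiran‑2‑yl)undeca‑3,7‑diene‑1,6‑diol (about 1:1 at the oxirane carbon)
Conditions: Me3S+ I− (1.5 equiv), n‑BuLi (1.4 equiv), THF, −10 → 0 °C
Reagents that add atoms: trimethylsulfonium iodide, C[S+](C)C.[I-]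
Why: Corey–Chaykovsky methylene transfer to the ketone gives the 2,2‑disubstituted oxirane (C4–C18); its new centre is formed unselectively but becomes a planar radical in the next step, so both epimers converge.

**Step 8**
Reactants: 10 (3E,6S,7E)‑4,8‑dimethyl‑11‑(2‑methyloxiran‑2‑yl)undeca‑3,7‑diene‑1,6‑diol
Product: 11 (4R,5R,6S,9S,10R)‑13,14,15,16‑tetranorlabd‑8(17)‑ene‑6,12,18‑triol (6α‑OH, 4α‑CH2OH, trans‑decalin, 9β‑hydroxyethyl)
Conditions: Cp2TiCl2 (2.5 equiv), Mn (8 equiv), THF, rt; 10 added over 1 h (0.02 M); 1 M HCl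
Reagents that add atoms: none
Why: Proposed new method: Cp2TiCl (trivalent titanium) opens the oxirane homolytically to the tertiary C4 radical carrying CH2OTiCp2Cl, which closes ring A and then ring B by two 6‑endo chair additions through the E,E‑diene (trans‑decalin, 9β side chain), and the tertiary C8 radical is captured by a second Cp2TiCl and loses a C17 hydrogen to give the 8(17)‑alkene; the bulky CH2OTi group takes the equatorial (4α) position, and at C5 allylic 1,3‑strain with the C20 methyl keeps H6 in the alkene plane while the free 6‑hydroxyl lies on the side of the incoming C18–O–Ti unit, where it can hydrogen‑bond to the titanium alkoxide, with the larger C7 branch anti to the forming bond, so O6 ends equatorial (6α) and the one carbinol fixes C4, C5, C9 and C10; the closest known reaction is the Nugent–RajanBabu/Cp2TiCl radical cyclization of 2,3‑epoxypolyprenes to 8(17)‑ene bicycles, extended here to a 2,2‑disubstituted oxirane initiator and to relay from an allylic carbinol.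

**Step 9**
Reactants: 11 (4R,5R,6S,9S,10R)‑13,14,15,16‑tetranorlabd‑8(17)‑ene‑6,12,18‑triol
Product: 12 (4R,5R,6S,9S,10R)‑12‑iodo‑13,14,15,16‑tetranorlabd‑8(17)‑ene‑6,18‑diol
Conditions: I2 (1.1 equiv), PPh3 (1.1 equiv), imidazole (2.2 equiv), CH2Cl2, 0 °C
Reagents that add atoms: iodine, II
Why: Garegg–Samuelsson (Appel‑type) iodination; SN2 displacement of the alkoxyphosphonium ion is fast only at the unhindered C12 primary carbinol, and the neopentyl C18 and secondary C6 hydroxyls are left.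

**Step 10**
Reactants: 12 (4R,5R,6S,9S,10R)‑12‑iodo‑13,14,15,16‑tetranorlabd‑8(17)‑ene‑6,18‑diol
Product: 13 (4R,5R,6S,9S,10R)‑15,16‑dinorlabd‑8(17)‑en‑13‑yne‑6,18‑diol
Conditions: LiC≡CH·H2NCH2CH2NH2 (5 equiv), DMSO, rt
Reagents that add atoms: lithium acetylide ethylenediamine complex, [Li+].[C-]#C.NCCN
Why: SN2 acetylide alkylation of the primary iodide adds C13–C14; with no silyl group present the alkoxides formed cannot cause migrations, and no stereocentre is touched.

**Step 11**
Reactants: 13 (4R,5R,6S,9S,10R)‑15,16‑dinorlabd‑8(17)‑en‑13‑yne‑6,18‑diol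
Product: 15 (4R,5R,6S,9S,10R,13E)‑labda‑8(17),13‑diene‑6,15,18‑triol, via alkenyl(dimethyl)alane bis‑alkoxide 14 (not isolated)
Conditions: Me3Al (4.5 equiv), Cp2ZrCl2 (0.3 equiv), CH2Cl2, 0 °C → rt; evaporate; n‑BuLi, THF, −78 °C; (CH2O)n, → rt; aq. Rochelle salt
Reagents that add atoms: trimethylaluminium, C[Al](C)C; formaldehyde (as paraformaldehyde), C=O
Why: a third Negishi syn‑methylalumination and hydroxymethylation sets the 13E trisubstituted alkene and adds C15 and C16; the 1,1‑disubstituted exocyclic alkene does not carbometalate under Cp2ZrCl2 catalysis.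

**Step 12**
Reactants: 15 (4R,5R,6S,9S,10R,13E)‑labda‑8(17),13‑diene‑6,15,18‑triol
Product: 16 (4R,5R,6S,9S,10R,13E)‑6‑hydroxylabda‑8(17),13‑diene‑15,18‑dial
Conditions: [Cu(MeCN)4]OTf (10 mol %), 2,2′‑bipyridine (10 mol %), TEMPO (10 mol %), N‑methylimidazole (20 mol %), air, MeCN, rt → 40 °C
Reagents that add atoms: none
Why: Hoover–Stahl copper/TEMPO aerobic oxidation is selective for primary over secondary alcohols, so the allylic C15 and neopentyl C18 carbinols become aldehydes while the hindered 6‑hydroxyl stays; C4 is quaternary and cannot epimerise.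

**Step 13**
Reactants: 17 4‑methylfuran‑2(5H)‑one
Product: 18 4‑methyl‑2‑(trimethylsilyloxy)furan
Conditions: Me3SiOTf (1.1 equiv), Et3N (1.3 equiv), Et2O, 0 °C; distil
Reagents that add atoms: trimethylsilyl trifluoromethanesulfonate, C[Si](C)(C)OS(=O)(=O)C(F)(F)F
Why: soft enolisation and O‑silylation of the butenolide gives the silyl dienol ether (2‑silyloxyfuran) whose C5 is the nucleophilic γ‑carbon.

**Step 14**
Reactants: 16 (4R,5R,6S,9S,10R,13E)‑6‑hydroxylabda‑8(17),13‑diene‑15,18‑dial; 18 4‑methyl‑2‑(trimethylsilyloxy)furan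
Product: 20 CNP0113661.1 (target), via 15‑O‑trimethylsilyl aldol adduct 19 (not isolated)
Conditions: 18 (1.6 equiv), Ti(OiPr)4 (20 mol %), (R)‑BINOL (20 mol %), Et2O, −20 °C; then 1 M HCl, THF, 0 °C
Reagents that add atoms: none
Why: titanium–BINOL‑catalysed vinylogous Mukaiyama aldol in which the furan γ‑carbon adds to the Re face of the enal through an open transition state that gives the threo adduct (15S, lactone carbon S), the ligand and not the remote decalin fixing the facial sense, while the neopentyl C18 formyl group (also able to rest as its lactol with the 6‑hydroxyl) does not compete; dilute acid removes the O‑silyl group.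

## Compound list

1 | 5‑bromopent‑1‑ene | C=CCCCBr | starting material
2 | hept‑1‑en‑6‑yne | C=CCCCC#C | intermediate
3 | dimethyl[(1E)‑2‑methylhepta‑1,6‑dien‑1‑yl]alane | C=CCCC/C(C)=C/[Al](C)C | intermediate
4 | (2E)‑3‑methylocta‑2,7‑dien‑1‑ol | C=CCCC/C(C)=C/CO | intermediate
5 | (2E)‑3‑methylocta‑2,7‑dienal | C=CCCC/C(C)=C/C=O | intermediate
6 | (4S,5E)‑6‑methylundeca‑5,10‑dien‑1‑yn‑4‑ol | C#CC[C@H](O)/C=C(C)/CCCC=C | intermediate
7 | [(1E,4S,5E)‑4‑(dimethylalumanyloxy)‑2,6‑dimethylundeca‑1,5,10‑trien‑1‑yl]dimethylalane | C[Al](C)/C=C(C)/C[C@H](O[Al](C)C)/C=C(C)/CCCC=C | intermediate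
8 | (3E,6S,7E)‑4,8‑dimethyltrideca‑3,7,12‑triene‑1,6‑diol | OCC/C=C(C)/C[C@H](O)/C=C(C)/CCCC=C | intermediate
9 | (6E,8S,10E)‑8,13‑dihydroxy‑6,10‑dimethyltrideca‑6,10‑dien‑2‑one | OCC/C=C(C)/C[C@H](O)/C=C(C)/CCCC(C)=O | intermediate
10 | (3E,6S,7E)‑4,8‑dimethyl‑11‑(2‑methyloxiran‑2‑yl)undeca‑3,7‑diene‑1,6‑diol, both epimers at the oxirane carbon | OCC/C=C(C)/C[C@H](O)/C=C(C)/CCCC1(C)CO1 | intermediate
11 | (4R,5R,6S,9S,10R)‑13,14,15,16‑tetranorlabd‑8(17)‑ene‑6,12,18‑triol | C=C1C[C@H](O)[C@@H]2[C@](C)(CCC[C@@]2(C)CO)[C@H]1CCO | intermediate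
12 | (4R,5R,6S,9S,10R)‑12‑iodo‑13,14,15,16‑tetranorlabd‑8(17)‑ene‑6,18‑diol | C=C1C[C@H](O)[C@@H]2[C@](C)(CCC[C@@]2(C)CO)[C@H]1CCI | intermediate
13 | (4R,5R,6S,9S,10R)‑15,16‑dinorlabd‑8(17)‑en‑13‑yne‑6,18‑diol | C=C1C[C@H](O)[C@@H]2[C@](C)(CCC[C@@]2(C)CO)[C@H]1CCC#C | intermediate
14 | (13E)‑14‑(dimethylalumanyl)‑15‑norlabda‑8(17),13‑diene‑6,18‑diol bis(dimethylaluminium) alkoxide | C=C1C[C@H](O[Al](C)C)[C@@H]2[C@](C)(CCC[C@@]2(C)CO[Al](C)C)[C@H]1CC/C(C)=C/[Al](C)C | intermediate
15 | (4R,5R,6S,9S,10R,13E)‑labda‑8(17),13‑diene‑6,15,18‑triol | C=C1C[C@H](O)[C@@H]2[C@](C)(CCC[C@@]2(C)CO)[C@H]1CC/C(C)=C/CO | intermediate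
16 | (4R,5R,6S,9S,10R,13E)‑6‑hydroxylabda‑8(17),13‑diene‑15,18‑dial | C=C1C[C@H](O)[C@@H]2[C@](C)(CCC[C@@]2(C)C=O)[C@H]1CC/C(C)=C/C=O | intermediate
17 | 4‑methylfuran‑2(5H)‑one | CC1=CC(=O)OC1 | starting material
18 | 4‑methyl‑2‑(trimethylsilyloxy)furan | Cc1coc(O[Si](C)(C)C)c1 | intermediate
19 | 15‑O‑trimethylsilyl ether of 20 | C=C1C[C@H](O)[C@@H]2[C@](C)(CCC[C@@]2(C)C=O)[C@H]1CC/C(C)=C/[C@H](O[Si](C)(C)C)[C@H]1OC(=O)C=C1C | intermediate
20 | (4R,5R,6S,9S,10R,13E,15S)‑6,15‑dihydroxy‑15‑[(2S)‑3‑methyl‑5‑oxo‑2,5‑dihydrofuran‑2‑yl]labda‑8(17),13‑dien‑18‑al (CNP0113661.1) | C=C1C[C@H](O)[C@@H]2[C@](C)(CCC[C@@]2(C)C=O)[C@H]1CC/C(C)=C/[C@H](O)[C@H]1OC(=O)C=C1C | target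

## Step count and risks

Total step count: 14. Longest linear sequence: 13 (steps 1–12 and 14; step 13 is a one‑step side branch).

**Step 8 (bicyclization).** The risks are the relay from C6 to C5 (and the CH2O‑equatorial preference at C4), loss of the C4 radical by reduction or deoxygenation before it cyclises, and alkene regioisomers on termination. The fallback sets out from 10 and comes back at 11. Et2Al–TMP (diethylaluminium 2,2,6,6‑tetramethylpiperidide, toluene, 0 °C) isomerises the oxirane by removing a proton from its methyl group and gives (3E,6S,7E)‑11‑(hydroxymethyl)‑4,8‑dimethyldodeca‑3,7,11‑triene‑1,6‑diol F1, whose terminus is a 2‑substituted allylic alcohol. A cobalt hydride made from chloro[N,N′‑bis(3,5‑di‑tert‑butylsalicylidene)‑1,2‑cyclohexanediaminato]cobalt and PhSiH3 (benzene, rt) then transfers a hydrogen atom to the CH2 end of that 1,1‑disubstituted alkene. The tertiary C4 radical (now carrying CH2OH and the new CH3) runs the same two 6‑endo closures, and cobalt takes a C17 hydrogen back from the C8 radical, so this cycloisomerization gives 11 directly. Initiation and termination both differ from the titanium route.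

**Step 12 (double oxidation).** The risks are a sluggish neopentyl C18 carbinol and over‑oxidation of the 6,18‑lactol to the lactone. The fallback sets out from 15 and comes back at 20. Et3SiOTf/2,6‑lutidine silylates all three hydroxyls to give the 6,15,18‑tris‑O‑triethylsilyl ether F2. Swern conditions ((COCl)2, DMSO, Et3N, −78 → −30 °C) cleave and oxidise the two primary triethylsilyl ethers and leave the secondary one, giving the 6‑O‑triethylsilyl dialdehyde F3, in which no lactol can form. The aldol of step 14 with 18 then gives the 6‑O‑triethylsilyl 15‑O‑trimethylsilyl adduct F4, and the same dilute‑acid work‑up (HF·pyridine if needed) removes both silyl groups to give 20.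

**Step 14 (vinylogous aldol).** The risks are competition between the two aldehydes and the threo/erythro ratio and enantioselectivity on a β,β‑disubstituted enal. The fallback sets out from 15 and comes back at 19. MnO2 oxidises only the allylic C15 hydroxyl and gives the 6,18‑dihydroxy enal F5, so the titanium–BINOL aldol with 18 meets a single aldehyde; a non‑acidic work‑up gives the 15‑O‑trimethylsilyl 6,18‑diol adduct F6. The copper/TEMPO oxidation of step 12 then converts the lone primary C18 alcohol of F6 into the aldehyde, which is 19, and acid work‑up gives 20.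

## Further compounds

F1 | step 8 | (3E,6S,7E)‑11‑(hydroxymethyl)‑4,8‑dimethyldodeca‑3,7,11‑triene‑1,6‑diol | OCC/C=C(C)/C[C@H](O)/C=C(C)/CCCC(=C)CO
F2 | step 12 | (4R,5R,6S,9S,10R,13E)‑6,15,18‑tris(triethylsilyloxy)labda‑8(17),13‑diene | C=C1C[C@H](O[Si](CC)(CC)CC)[C@@H]2[C@](C)(CCC[C@@]2(C)CO[Si](CC)(CC)CC)[C@H]1CC/C(C)=C/CO[Si](CC)(CC)CC
F3 | step 12 | (4R,5R,6S,9S,10R,13E)‑6‑(triethylsilyloxy)labda‑8(17),13‑diene‑15,18‑dial | C=C1C[C@H](O[Si](CC)(CC)CC)[C@@H]2[C@](C)(CCC[C@@]2(C)C=O)[C@H]1CC/C(C)=C/C=O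
F4 | step 12 | 6‑O‑triethylsilyl 15‑O‑trimethylsilyl ether of 20 | C=C1C[C@H](O[Si](CC)(CC)CC)[C@@H]2[C@](C)(CCC[C@@]2(C)C=O)[C@H]1CC/C(C)=C/[C@H](O[Si](C)(C)C)[C@H]1OC(=O)C=C1C
F5 | step 14 | (4R,5R,6S,9S,10R,13E)‑6,18‑dihydroxylabda‑8(17),13‑dien‑15‑al | C=C1C[C@H](O)[C@@H]2[C@](C)(CCC[C@@]2(C)CO)[C@H]1CC/C(C)=C/C=O
F6 | step 14 | (4R,5R,6S,9S,10R,13E,15S)‑15‑[(2S)‑3‑methyl‑5‑oxo‑2,5‑dihydrofuran‑2‑yl]‑15‑(trimethylsilyloxy)labda‑8(17),13‑diene‑6,18‑diol | C=C1C[C@H](O)[C@@H]2[C@](C)(CCC[C@@]2(C)CO)[C@H]1CC/C(C)=C/[C@H](O[Si](C)(C)C)[C@H]1OC(=O)C=C1C
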